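**Strategy**

- Retrosynthetic cuts, in order: the phenolic O–benzyl bond and C3–CH2OH (back to C3–CO2Me); the furan ring of the benzofuran at O1′–C2′ and C3′–C3a′ (giving an o-iodophenol and an aryl alkyne, whose terminal carbon comes from an aldehyde); the C2–C3 bond of the dihydrofuran ring; the aryl–C(diazo) bond; the ArO–CH2Ar ether bond.
- Forward order: two bought benzene rings are joined as a benzyl aryl ether, the diazoacetate is attached at the iodide, and the dihydrofuran ring is closed by carbene C–H insertion. C3 is then epimerised, the aldehyde becomes an alkyne, and Sonogashira coupling with the third bought ring closes the furan ring of the benzofuran. Ester reduction and debenzylation finish.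
- Enabling feature: in the dihydrofuran ring, C2 carries both the ring oxygen O1 and the 4-hydroxy-3-methoxyphenyl group, so it is a former ArO–CH2–Ar methylene. Its neighbour C3 sits on C3a of the fused benzene ring and bears one oxygenated carbon, so it is a former ester-substituted carbene carbon. O1 (on C7a) and C3 (on C3a) are ortho on the same benzene ring, which puts the methylene C–H in a 1,5 relationship to the carbene.
- Stereochemistry: C2 (S) comes from the chiral dirhodium carboxylate, which selects one enantiotopic methylene hydrogen. C3 is equilibrated to trans under control of C2 (3S ester, which is the 3R alcohol of the target by priority change only).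

Key step: step 4

Assumption: Rh2(R-PTTL)4 is taken to give the 2S product, by analogy with the sense of induction known for this catalyst family with benzyl aryl ethers (S ligands giving 2R); if the sense is reversed here, Rh2(S-PTTL)4 is used with no other change.

**Route**

Step 1
Reactants: 1 (4-benzyloxy-3-methoxyphenyl)methanol
Product: 2 1-benzyloxy-4-(chloromethyl)-2-methoxybenzene
Conditions: SOCl2 (1.2 equiv), CH2Cl2, 0 °C to rt; concentrate, use crude
Reagents that add atoms: thionyl chloride, O=S(Cl)Cl
Why: Chlorodehydroxylation of an electron-rich benzylic alcohol with thionyl chloride is fast at 0 °C and leaves both aryl ethers untouched; the chloride is used at once because it self-alkylates on storage.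

Step 2
Reactants: 2 1-benzyloxy-4-(chloromethyl)-2-methoxybenzene; 3 4-hydroxy-3-iodo-5-methoxybenzaldehyde (5-iodovanillin)
Product: 4 4-[(4-benzyloxy-3-methoxyphenyl)methoxy]-3-iodo-5-methoxybenzaldehyde
Conditions: K2CO3, DMF, 50 °C
Reagents that add atoms: none
Why: Williamson ether synthesis, in which the acidic phenoxide of 3 displaces chloride from the reactive benzylic chloride (SN2), and the aldehyde and aryl iodide are inert to carbonate.

Step 3
Reactants: 4 4-[(4-benzyloxy-3-methoxyphenyl)methoxy]-3-iodo-5-methoxybenzaldehyde; 5 ethyl diazoacetate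
Product: 6 ethyl 2-diazo-2-{2-[(4-benzyloxy-3-methoxyphenyl)methoxy]-5-formyl-3-methoxyphenyl}acetate
Conditions: Pd(PPh3)4 (5 mol %), Ag2CO3 (0.5 equiv), Et3N (1.3 equiv), toluene, rt, dark
Reagents that add atoms: none
Why: Cross-coupling of an aryl iodide with the C–H bond of ethyl diazoacetate under zerovalent palladium (oxidative addition, silver-assisted transfer of the diazoacetate to palladium, reductive elimination with the diazo group kept) is a known route to aryldiazoacetates at room temperature, and the formyl group should survive because neither an amidine base nor a Lewis acid is present to trigger addition of the diazo ester to it.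

Step 4
Reactants: 6 ethyl 2-diazo-2-{2-[(4-benzyloxy-3-methoxyphenyl)methoxy]-5-formyl-3-methoxyphenyl}acetate
Product: 7 ethyl (2S,3R)-2-(4-benzyloxy-3-methoxyphenyl)-5-formyl-7-methoxy-2,3-dihydrobenzofuran-3-carboxylate (cis)
Conditions: Rh2(R-PTTL)4 [dirhodium tetrakis(N-phthaloyl-(R)-tert-leucinate)] (2 mol %), toluene, 4 Å MS, −78 °C, slow addition of 6
Reagents that add atoms: none
Why: The dirhodium carboxylate expels dinitrogen from 6 to give a donor/acceptor rhodium carbene, which inserts into a C–H bond of the ArO–CH2–Ar methylene in a concerted but asynchronous, hydride-transfer-like event through a five-membered transition state. The closest known reaction type is the enantioselective intramolecular 1,5 C–H insertion of ortho-benzyloxy aryldiazoacetates under dirhodium N-phthaloyl-tert-leucinate catalysis, which delivers cis-2-aryl-2,3-dihydrobenzofuran-3-carboxylates. The dihydrofuran ring closes by this 1,5 insertion, C2–C3 being the only new ring bond (the carbene carbon becomes C3, the ether methylene becomes C2). C2 is set by the chiral carboxylate ligands, which expose one of the two enantiotopic methylene hydrogens to the carbene (R ligands assumed for 2S), while C3 is formed cis to the aryl group as the kinetic consequence of the same transition state and is corrected in step 5. The step needs enantiotopic C–H discrimination and chemoselectivity over attack of a formyl oxygen on the carbene (carbonyl ylide) and over addition to the arene rings; the double activation of the C–H bond by the ether oxygen and the electron-rich 4-benzyloxy-3-methoxyphenyl ring, its fixed 1,5 distance from the carbene, and slow addition of 6 to the catalyst at −78 °C in toluene should secure the second.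

Step 5
Reactants: 7 ethyl (2S,3R)-2-(4-benzyloxy-3-methoxyphenyl)-5-formyl-7-methoxy-2,3-dihydrobenzofuran-3-carboxylate (cis)
Product: 10 methyl (2S,3S)-2-(4-benzyloxy-3-methoxyphenyl)-5-formyl-7-methoxy-2,3-dihydrobenzofuran-3-carboxylate (trans), via cis methyl ester 8 (not isolated), via trans ethyl ester 9 (not isolated)
Conditions: NaOMe (0.5 equiv), MeOH–THF, 0 °C to rt; AcOH quench
Reagents that add atoms: methanol (solvent, delivered as methoxide), CO
Why: Base epimerisation through the ester enolate moves the C3 ester trans to the C2 aryl group (thermodynamic control by the untouched C2 centre, giving 3S) while methoxide transesterifies ethyl to methyl in the methanol solvent; ring opening by β-elimination of the aryloxide is a stereoelectronically disfavoured retro-5-endo-trig process, and the benzyl-capped phenol cannot open the ring through a quinone methide.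

Step 6
Reactants: 10 methyl (2S,3S)-2-(4-benzyloxy-3-methoxyphenyl)-5-formyl-7-methoxy-2,3-dihydrobenzofuran-3-carboxylate (trans); 11 dimethyl (1-diazo-2-oxopropyl)phosphonate (Ohira–Bestmann reagent)
Product: 12 methyl (2S,3S)-2-(4-benzyloxy-3-methoxyphenyl)-5-ethynyl-7-methoxy-2,3-dihydrobenzofuran-3-carboxylate
Conditions: K2CO3, MeOH–THF, 0 °C to rt
Reagents that add atoms: none
Why: Seyferth–Gilbert homologation in the Ohira–Bestmann variant, in which methanolysis of 11 releases the diazomethylphosphonate anion that turns the non-enolisable aryl aldehyde into the terminal alkyne, under carbonate/methanol conditions that cannot change the already thermodynamic trans methyl ester.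

Step 7
Reactants: 13 4-(3-hydroxypropyl)-2-methoxyphenol (dihydroconiferyl alcohol)
Product: 14 4-(3-hydroxypropyl)-2-iodo-6-methoxyphenol
Conditions: I2, NaHCO3, THF–H2O, 0 °C to rt; Na2S2O3 quench
Reagents that add atoms: iodine, II
Why: Electrophilic aromatic iodination of the phenol(ate) goes to the only free position ortho to the hydroxyl group (para is blocked by the side chain, the other ortho position by methoxy), and the primary alcohol is inert to iodine/bicarbonate.

Step 8
Reactants: 12 methyl (2S,3S)-2-(4-benzyloxy-3-methoxyphenyl)-5-ethynyl-7-methoxy-2,3-dihydrobenzofuran-3-carboxylate; 14 4-(3-hydroxypropyl)-2-iodo-6-methoxyphenol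
Product: 16 methyl (2S,3S)-2-(4-benzyloxy-3-methoxyphenyl)-5-[5-(3-hydroxypropyl)-7-methoxybenzofuran-2-yl]-7-methoxy-2,3-dihydrobenzofuran-3-carboxylate, via o-alkynylphenol 15 (not isolated)
Conditions: PdCl2(PPh3)2 (5 mol %), CuI (5 mol %), Et3N, DMF, degassed, 65 °C
Reagents that add atoms: none
Why: Sonogashira coupling of the terminal alkyne with the o-iodophenol is followed in the same pot by 5-endo-dig attack of the phenol oxygen on the metal-activated alkyne, a much-used domino route to 2-arylbenzofurans that tolerates free hydroxyl groups; triethylamine cannot disturb the trans ester, which is already the stable epimer.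

Step 9
Reactants: 16 methyl (2S,3S)-2-(4-benzyloxy-3-methoxyphenyl)-5-[5-(3-hydroxypropyl)-7-methoxybenzofuran-2-yl]-7-methoxy-2,3-dihydrobenzofuran-3-carboxylate
Product: 17 3-{2-[(2S,3R)-2-(4-benzyloxy-3-methoxyphenyl)-3-(hydroxymethyl)-7-methoxy-2,3-dihydrobenzofuran-5-yl]-7-methoxybenzofuran-5-yl}propan-1-ol
Conditions: LiAlH4 (2.5 equiv), THF, 0 °C; aqueous potassium sodium tartrate work-up
Reagents that add atoms: none
Why: Hydride reduction of the methyl ester to the primary alcohol with LiAlH4 breaks no bond at C3 (the descriptor changes from S to R only through the priority rules) and leaves the benzofuran and the benzyl ether alone.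

Step 10
Reactants: 17 3-{2-[(2S,3R)-2-(4-benzyloxy-3-methoxyphenyl)-3-(hydroxymethyl)-7-methoxy-2,3-dihydrobenzofuran-5-yl]-7-methoxybenzofuran-5-yl}propan-1-ol
Product: 18 4-{(2S,3R)-3-(hydroxymethyl)-5-[5-(3-hydroxypropyl)-7-methoxybenzofuran-2-yl]-7-methoxy-2,3-dihydrobenzofuran-2-yl}-2-methoxyphenol (CNP0308311.1)
Conditions: H2 (1 atm), Pd/C (10 wt %), EtOAc–MeOH, rt, stopped at consumption of 17
Reagents that add atoms: none
Why: Catalytic hydrogenolysis of a benzyl aryl ether over palladium on carbon at one atmosphere is much faster than cleavage of the cyclic C2–O1 benzylic bond or saturation of the benzofuran, so stopping at full conversion of 17 should free the phenol selectively.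

**Compound list**

1 | (4-benzyloxy-3-methoxyphenyl)methanol | COc1cc(CO)ccc1OCc1ccccc1 | starting material
2 | 1-benzyloxy-4-(chloromethyl)-2-methoxybenzene | COc1cc(CCl)ccc1OCc1ccccc1 | intermediate
3 | 4-hydroxy-3-iodo-5-methoxybenzaldehyde (5-iodovanillin) | COc1cc(C=O)cc(I)c1O | starting material
4 | 4-[(4-benzyloxy-3-methoxyphenyl)methoxy]-3-iodo-5-methoxybenzaldehyde | COc1cc(COc2c(I)cc(C=O)cc2OC)ccc1OCc1ccccc1 | intermediate
5 | ethyl diazoacetate | CCOC(=O)C=[N+]=[N-] | starting material
6 | ethyl 2-diazo-2-{2-[(4-benzyloxy-3-methoxyphenyl)methoxy]-5-formyl-3-methoxyphenyl}acetate | CCOC(=O)C(=[N+]=[N-])c1cc(C=O)cc(OC)c1OCc1ccc(OCc2ccccc2)c(OC)c1 | intermediate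
7 | ethyl (2S,3R)-2-(4-benzyloxy-3-methoxyphenyl)-5-formyl-7-methoxy-2,3-dihydrobenzofuran-3-carboxylate (cis) | COc1cc([C@H]2Oc3c(OC)cc(C=O)cc3[C@H]2C(=O)OCC)ccc1OCc1ccccc1 | intermediate
8 | methyl (2S,3R)-2-(4-benzyloxy-3-methoxyphenyl)-5-formyl-7-methoxy-2,3-dihydrobenzofuran-3-carboxylate (cis methyl ester) | COc1cc([C@H]2Oc3c(OC)cc(C=O)cc3[C@H]2C(=O)OC)ccc1OCc1ccccc1 | intermediate (not isolated)
9 | ethyl (2S,3S)-2-(4-benzyloxy-3-methoxyphenyl)-5-formyl-7-methoxy-2,3-dihydrobenzofuran-3-carboxylate (trans ethyl ester) | COc1cc([C@H]2Oc3c(OC)cc(C=O)cc3[C@@H]2C(=O)OCC)ccc1OCc1ccccc1 | intermediate (not isolated)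
10 | methyl (2S,3S)-2-(4-benzyloxy-3-methoxyphenyl)-5-formyl-7-methoxy-2,3-dihydrobenzofuran-3-carboxylate (trans) | COc1cc([C@H]2Oc3c(OC)cc(C=O)cc3[C@@H]2C(=O)OC)ccc1OCc1ccccc1 | intermediate
11 | dimethyl (1-diazo-2-oxopropyl)phosphonate | COP(=O)(OC)C(=[N+]=[N-])C(C)=O | starting material
12 | methyl (2S,3S)-2-(4-benzyloxy-3-methoxyphenyl)-5-ethynyl-7-methoxy-2,3-dihydrobenzofuran-3-carboxylate | COc1cc([C@H]2Oc3c(OC)cc(C#C)cc3[C@@H]2C(=O)OC)ccc1OCc1ccccc1 | intermediate
13 | 4-(3-hydroxypropyl)-2-methoxyphenol | COc1cc(CCCO)ccc1O | starting material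
14 | 4-(3-hydroxypropyl)-2-iodo-6-methoxyphenol | COc1cc(CCCO)cc(I)c1O | intermediate
15 | methyl (2S,3S)-2-(4-benzyloxy-3-methoxyphenyl)-5-{[2-hydroxy-5-(3-hydroxypropyl)-3-methoxyphenyl]ethynyl}-7-methoxy-2,3-dihydrobenzofuran-3-carboxylate | COc1cc([C@H]2Oc3c(OC)cc(C#Cc4cc(CCCO)cc(OC)c4O)cc3[C@@H]2C(=O)OC)ccc1OCc1ccccc1 | intermediate (not isolated)
16 | methyl (2S,3S)-2-(4-benzyloxy-3-methoxyphenyl)-5-[5-(3-hydroxypropyl)-7-methoxybenzofuran-2-yl]-7-methoxy-2,3-dihydrobenzofuran-3-carboxylate | COc1cc([C@H]2Oc3c(OC)cc(-c4cc5cc(CCCO)cc(OC)c5o4)cc3[C@@H]2C(=O)OC)ccc1OCc1ccccc1 | intermediate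
17 | 3-{2-[(2S,3R)-2-(4-benzyloxy-3-methoxyphenyl)-3-(hydroxymethyl)-7-methoxy-2,3-dihydrobenzofuran-5-yl]-7-methoxybenzofuran-5-yl}propan-1-ol | COc1cc([C@H]2Oc3c(OC)cc(-c4cc5cc(CCCO)cc(OC)c5o4)cc3[C@@H]2CO)ccc1OCc1ccccc1 | intermediate
18 | 4-{(2S,3R)-3-(hydroxymethyl)-5-[5-(3-hydroxypropyl)-7-methoxybenzofuran-2-yl]-7-methoxy-2,3-dihydrobenzofuran-2-yl}-2-methoxyphenol | COc1cc([C@H]2Oc3c(OC)cc(-c4cc5cc(CCCO)cc(OC)c5o4)cc3[C@@H]2CO)ccc1O | target

**Step count**

Total: 10 steps. Longest linear sequence: 9 steps (steps 1–6 and 8–10, from 1); step 7 is a one-step side branch.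

**Steps most likely to fail**

Step 3. What may go wrong is aldol-type addition of the metallated diazoacetate to the formyl group, or decomposition of the diazo ester at palladium outpacing oxidative addition next to the bulky ortho ether. The fallback sets out from 4 and returns at 6, and avoids any palladium–diazo intermediate. The aldehyde of 4 is masked with HC(OMe)3 and catalytic pyridinium p-toluenesulfonate in MeOH as the dimethyl acetal 1-benzyloxy-4-{[4-(dimethoxymethyl)-2-iodo-6-methoxyphenoxy]methyl}-2-methoxybenzene F1. Negishi coupling of F1 with the Reformatsky reagent BrZnCH2CO2Et (Pd(dba)2, XPhos, THF, rt) forms the aryl–CH2 bond and gives ethyl 2-{2-[(4-benzyloxy-3-methoxyphenyl)methoxy]-5-(dimethoxymethyl)-3-methoxyphenyl}acetate F2. Pyridinium p-toluenesulfonate in acetone–water then frees the aldehyde as ethyl 2-{2-[(4-benzyloxy-3-methoxyphenyl)methoxy]-5-formyl-3-methoxyphenyl}acetate F3. Regitz diazo transfer with 4-acetamidobenzenesulfonyl azide and DBU in MeCN at 0 °C converts F3 into 6.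

Step 4. What may go wrong is insufficient discrimination between the two enantiotopic methylene hydrogens, because the doubly activated C–H bond reacts through an early transition state and the flanking methoxy group alters the conformation of the ether. The fallback sets out from 6 and returns at 10, and takes the absolute configuration from resolution instead of catalyst control. Compound 6 is decomposed with achiral Rh2(OAc)4 in CH2Cl2 at rt (slow addition) to give racemic ethyl 2-(4-benzyloxy-3-methoxyphenyl)-5-formyl-7-methoxy-2,3-dihydrobenzofuran-3-carboxylate as a cis/trans mixture F4. NaOMe in MeOH, as in step 5, converges this through the not yet equilibrated racemic methyl ester (cis/trans mixture) F5, which is not isolated, on the racemic trans methyl ester F6. Preparative chromatography on a polysaccharide chiral stationary phase separates the enantiomers: the (2S,3S) enantiomer is 10, and the (2R,3R) enantiomer, methyl (2R,3R)-2-(4-benzyloxy-3-methoxyphenyl)-5-formyl-7-methoxy-2,3-dihydrobenzofuran-3-carboxylate F7, is set aside.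

Step 5. What may go wrong is β-elimination of the aryloxide from the C3 enolate, made easier by the para formyl group, which would open the ring and erode the configuration at C2; base-induced consumption of the aldehyde is a lesser concern. The fallback sets out from 7 and returns at 10, and removes the activating formyl group before base is applied. Compound 7 is converted with HC(OMe)3 and catalytic pyridinium p-toluenesulfonate in MeOH into ethyl (2S,3R)-2-(4-benzyloxy-3-methoxyphenyl)-5-(dimethoxymethyl)-7-methoxy-2,3-dihydrobenzofuran-3-carboxylate F8. NaOMe in MeOH then gives, through the cis methyl ester acetal F9 and the trans ethyl ester acetal F10 (neither isolated), methyl (2S,3S)-2-(4-benzyloxy-3-methoxyphenyl)-5-(dimethoxymethyl)-7-methoxy-2,3-dihydrobenzofuran-3-carboxylate F11. Pyridinium p-toluenesulfonate in acetone–water releases the aldehyde and returns 10.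

**Further compounds**

F1 | step 3 | 1-benzyloxy-4-{[4-(dimethoxymethyl)-2-iodo-6-methoxyphenoxy]methyl}-2-methoxybenzene | COc1cc(COc2c(I)cc(C(OC)OC)cc2OC)ccc1OCc1ccccc1
F2 | step 3 | ethyl 2-{2-[(4-benzyloxy-3-methoxyphenyl)methoxy]-5-(dimethoxymethyl)-3-methoxyphenyl}acetate | CCOC(=O)Cc1cc(C(OC)OC)cc(OC)c1OCc1ccc(OCc2ccccc2)c(OC)c1
F3 | step 3 | ethyl 2-{2-[(4-benzyloxy-3-methoxyphenyl)methoxy]-5-formyl-3-methoxyphenyl}acetate | CCOC(=O)Cc1cc(C=O)cc(OC)c1OCc1ccc(OCc2ccccc2)c(OC)c1
F4 | step 4 | racemic ethyl 2-(4-benzyloxy-3-methoxyphenyl)-5-formyl-7-methoxy-2,3-dihydrobenzofuran-3-carboxylate (cis/trans mixture) | COc1cc(C2Oc3c(OC)cc(C=O)cc3C2C(=O)OCC)ccc1OCc1ccccc1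
F5 | step 4 | racemic methyl 2-(4-benzyloxy-3-methoxyphenyl)-5-formyl-7-methoxy-2,3-dihydrobenzofuran-3-carboxylate (cis/trans mixture, not isolated) | COc1cc(C2Oc3c(OC)cc(C=O)cc3C2C(=O)OC)ccc1OCc1ccccc1
F6 | step 4 | racemic trans methyl 2-(4-benzyloxy-3-methoxyphenyl)-5-formyl-7-methoxy-2,3-dihydrobenzofuran-3-carboxylate (2S,3S plus 2R,3R) | COc1cc([C@H]2Oc3c(OC)cc(C=O)cc3[C@@H]2C(=O)OC)ccc1OCc1ccccc1.COc1cc([C@@H]2Oc3c(OC)cc(C=O)cc3[C@H]2C(=O)OC)ccc1OCc1ccccc1
F7 | step 4 | methyl (2R,3R)-2-(4-benzyloxy-3-methoxyphenyl)-5-formyl-7-methoxy-2,3-dihydrobenzofuran-3-carboxylate | COc1cc([C@@H]2Oc3c(OC)cc(C=O)cc3[C@H]2C(=O)OC)ccc1OCc1ccccc1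
F8 | step 5 | ethyl (2S,3R)-2-(4-benzyloxy-3-methoxyphenyl)-5-(dimethoxymethyl)-7-methoxy-2,3-dihydrobenzofuran-3-carboxylate | COc1cc([C@H]2Oc3c(OC)cc(C(OC)OC)cc3[C@H]2C(=O)OCC)ccc1OCc1ccccc1
F9 | step 5 | methyl (2S,3R)-2-(4-benzyloxy-3-methoxyphenyl)-5-(dimethoxymethyl)-7-methoxy-2,3-dihydrobenzofuran-3-carboxylate (not isolated) | COc1cc([C@H]2Oc3c(OC)cc(C(OC)OC)cc3[C@H]2C(=O)OC)ccc1OCc1ccccc1
F10 | step 5 | ethyl (2S,3S)-2-(4-benzyloxy-3-methoxyphenyl)-5-(dimethoxymethyl)-7-methoxy-2,3-dihydrobenzofuran-3-carboxylate (not isolated) | COc1cc([C@H]2Oc3c(OC)cc(C(OC)OC)cc3[C@@H]2C(=O)OCC)ccc1OCc1ccccc1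
F11 | step 5 | methyl (2S,3S)-2-(4-benzyloxy-3-methoxyphenyl)-5-(dimethoxymethyl)-7-methoxy-2,3-dihydrobenzofuran-3-carboxylate | COc1cc([C@H]2Oc3c(OC)cc(C(OC)OC)cc3[C@@H]2C(=O)OC)ccc1OCc1ccccc1
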